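A direct plan would benzoylate phloroglucinol A1 under Friedel–Crafts conditions to 2,4,6-trihydroxybenzophenone A2 and would then attach both prenyl groups at ring carbons by phenolate alkylation, giving 2,4,6-trihydroxy-3,5-diprenylbenzophenone A3 as the substrate for a final methylation of one of the two ketone-flanked hydroxyls. The double C-prenylation would be weak, because the ambident phenolate would also react at oxygen and again at a carbon that already bears a prenyl group. The final mono-O-methylation would be weaker still, because the hydroxyl to be methylated is hydrogen-bonded to the ketone and flanked by a prenyl group, so that the para hydroxyl or both ortho hydroxyls would react in competition.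

The route would not decorate an arene; it would build the phloroglucinol ring last, in the manner of its biosynthesis. Ring atoms C2, C4 and C6 carry oxygen and C1 the benzoyl group, the pattern of a benzoyl-primed tetraketide. A triketide lactone, 4-methoxy-6-phenyl-3-prenyl-2-pyranone, already holds the methyl ether on the future C2 oxygen and one prenyl on the future C3. The enolate of methyl 5-methylhex-4-enoate would open it at the lactone carbonyl and the chain would close in the Claisen mode, forming C4–C5 and C6–C1 and the arene in one operation. Both prenyl groups would come from aliphatic enolate chemistry and no phenol would have to be chosen for methylation.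

Key step: step 6

Remark on the chemistry: the arene of the target is numbered with C1 bearing the benzoyl group, C2 the methoxy group, C3 and C5 the prenyl groups, C4 and C6 the hydroxyls. The target is achiral; the stereocentres of 3, 6, 15 and 16 would form racemic and are lost on enolisation or aromatisation. Compounds 1, 2, 4, 8, 10, 11 and LiN(i-Pr)2 solution are taken as commercial.

Step 1
Reactants: 1 ethyl acetoacetate; 2 prenyl bromide (1-bromo-3-methylbut-2-ene)
Product: 3 ethyl 2-acetyl-5-methylhex-4-enoate
Conditions: 1 (1.5 equiv), K2CO3 (1.2 equiv), acetone, reflux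
Reagents that add atoms: prenyl bromide, CC(C)=CCBr
Why: C-alkylation of the stabilised β-keto ester enolate by SN2 displacement at the primary allylic bromide, with the excess of 1 suppressing a second alkylation.

Step 2
Reactants: 3 ethyl 2-acetyl-5-methylhex-4-enoate; 4 methyl benzoate
Product: 6 ethyl 2-(3-methylbut-2-en-1-yl)-3,5-dioxo-5-phenylpentanoate, via dilithium dienolate 5 (not isolated)
Conditions: 3 (2.0 equiv), LiN(i-Pr)2 (4.0 equiv), THF, −78 → 0 °C; then 4 (1.0 equiv), 0 °C; 1 M HCl; excess 3 recovered
Reagents that add atoms: methyl benzoate, COC(=O)c1ccccc1
Why: γ-Acylation of a β-keto ester dianion (Claisen condensation), in which the more basic terminal carbon of 5 attacks the non-enolisable ester and the second equivalent of dianion takes up the proton of the more acidic product.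

Step 3
Reactants: 6 ethyl 2-(3-methylbut-2-en-1-yl)-3,5-dioxo-5-phenylpentanoate
Product: 7 4-hydroxy-3-(3-methylbut-2-en-1-yl)-6-phenyl-2H-pyran-2-one
Conditions: DBU (1.1 equiv), toluene, 80 °C; 1 M HCl
Reagents that add atoms: none
Why: Enol lactonisation, in which the enolate oxygen of the phenyl ketone attacks the ethyl ester (6-exo-trig) and the conjugated 4-hydroxy-2-pyranone is the thermodynamic sink, as is usual for 3,5-diketo esters.

Step 4
Reactants: 7 4-hydroxy-3-(3-methylbut-2-en-1-yl)-6-phenyl-2H-pyran-2-one; 8 dimethyl sulfate
Product: 9 4-methoxy-3-(3-methylbut-2-en-1-yl)-6-phenyl-2H-pyran-2-one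
Conditions: Me2SO4 (1.2 equiv), K2CO3 (1.5 equiv), acetone, reflux
Reagents that add atoms: dimethyl sulfate, COS(=O)(=O)OC
Why: O-Alkylation of the vinylogous carboxylate with a hard methyl electrophile, which for 4-hydroxy-2-pyranones should go mainly at the 4-oxygen; a minor 2-methoxy-4-pyranone isomer would be removed by chromatography.

Step 5
Reactants: 10 2-methylbut-3-en-2-ol; 11 trimethyl orthoacetate
Product: 13 methyl 5-methylhex-4-enoate, via mixed ketene acetal 12 (not isolated)
Conditions: 11 (3 equiv), EtCO2H (5 mol%), 110 → 140 °C, MeOH distilled off
Reagents that add atoms: trimethyl orthoacetate, COC(C)(OC)OC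
Why: Johnson–Claisen rearrangement, in which acid-catalysed exchange gives ketene acetal 12 and its [3,3]-sigmatropic shift forms the new C–C bond at the terminal alkene carbon and leaves the trisubstituted prenyl-type alkene.

Step 6
Reactants: 9 4-methoxy-3-(3-methylbut-2-en-1-yl)-6-phenyl-2H-pyran-2-one; 13 methyl 5-methylhex-4-enoate
Product: 17 (2,4-dihydroxy-6-methoxy-3,5-bis(3-methylbut-2-en-1-yl)phenyl)(phenyl)methanone, via lithium ester enolate 14 (not isolated), via open-chain keto ester 15 (not isolated), via cyclohexenedione tautomer 16 (not isolated)
Conditions: LiN(i-Pr)2 (1.5 equiv), 13 (1.6 equiv), THF, −78 °C; then 9 (1.0 equiv), −78 → 0 °C; then MeOH, 0 → 40 °C; 1 M HCl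
Reagents that add atoms: methyl 5-methylhex-4-enoate, COC(=O)CCC=C(C)C
Why: Proposed new method: the hard lithium enolate 14 should add to the lactone carbonyl (C2) of 9, and collapse of the tetrahedral adduct should expel the ring oxygen as a vinylogous β-diketonate, giving 15 (arene bond C4–C5) with the new ketone and the phenacyl carbon held cis on the enol ether double bond, as ring closure needs. The carbon α to the benzoyl group of this delocalised anion should then attack the methyl ester in a 6-exo-trig Claisen (Dieckmann-type) closure (arene bond C6–C1), the cyclisation mode of benzophenone synthase, and loss of methoxide gives 16, which enolises irreversibly to the arene. The closest known reactions are the Fujimoto–Belleau reaction (carbanion addition to an enol lactone with ring opening and carbocyclisation), the addition of Grignard reagents to C2 of 2-pyranones and the base-induced Claisen cyclisation of 3,5,7-triketo esters to acylphloroglucinols; an ester-enolate opening of a 4-alkoxy-2-pyranone followed by Claisen closure has not been shown. The step needs attack at C2 and not conjugate attack at C4 or C6, which the donating 4-methoxy group, the prenyl group on C3 and the phenyl group on C6 should secure for a lithium enolate at low temperature. It also needs C-acylation and not the aldol mode onto the benzoyl carbon, which would give a quaternary, non-aromatisable and therefore reversible adduct, while methanol lets the anions equilibrate so that the aromatisation drains them. No stereocentre is set, and the methyl ether cannot end up elsewhere, because the 4-oxygen of 9 becomes the C2 oxygen of 17 between the benzoyl-bearing carbon (C5 of 9) and the prenyl-bearing C3.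

Compound list
1 | ethyl acetoacetate | CCOC(=O)CC(C)=O | starting material
2 | prenyl bromide (1-bromo-3-methylbut-2-ene) | CC(C)=CCBr | starting material
3 | ethyl 2-acetyl-5-methylhex-4-enoate (racemic) | CCOC(=O)C(CC=C(C)C)C(C)=O | intermediate
4 | methyl benzoate | COC(=O)c1ccccc1 | starting material
5 | dilithium dienolate of 3 (ester enolate and terminal ketone enolate; not isolated) | CCOC(O[Li])=C(CC=C(C)C)C(=C)O[Li] | intermediate
6 | ethyl 2-(3-methylbut-2-en-1-yl)-3,5-dioxo-5-phenylpentanoate (racemic, largely enolised) | CCOC(=O)C(CC=C(C)C)C(=O)CC(=O)c1ccccc1 | intermediate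
7 | 4-hydroxy-3-(3-methylbut-2-en-1-yl)-6-phenyl-2H-pyran-2-one | CC(C)=CCC1=C(O)C=C(c2ccccc2)OC1=O | intermediate
8 | dimethyl sulfate | COS(=O)(=O)OC | starting material
9 | 4-methoxy-3-(3-methylbut-2-en-1-yl)-6-phenyl-2H-pyran-2-one | COC1=C(CC=C(C)C)C(=O)OC(c2ccccc2)=C1 | intermediate
10 | 2-methylbut-3-en-2-ol | C=CC(C)(C)O | starting material
11 | trimethyl orthoacetate | COC(C)(OC)OC | starting material
12 | 3-[(1-methoxyethenyl)oxy]-3-methylbut-1-ene (mixed ketene acetal; not isolated) | C=CC(C)(C)OC(=C)OC | intermediate
13 | methyl 5-methylhex-4-enoate | COC(=O)CCC=C(C)C | intermediate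
14 | lithium enolate of 13 (not isolated) | COC(O[Li])=CCC=C(C)C | intermediate
15 | methyl (4E)-5-methoxy-2,4-bis(3-methylbut-2-en-1-yl)-3,7-dioxo-7-phenylhept-4-enoate (formed as its lithium enolate, drawn as the neutral keto form; racemic at C2; not isolated) | COC(=O)C(CC=C(C)C)C(=O)/C(CC=C(C)C)=C(\CC(=O)c1ccccc1)OC | intermediate
16 | 6-benzoyl-5-methoxy-2,4-bis(3-methylbut-2-en-1-yl)cyclohex-4-ene-1,3-dione (keto tautomer of the target; not isolated) | O=C1C(CC=C(C)C)C(=O)C(CC=C(C)C)=C(OC)C1C(=O)c1ccccc1 | intermediate
17 | (2,4-dihydroxy-6-methoxy-3,5-bis(3-methylbut-2-en-1-yl)phenyl)(phenyl)methanone (achiral) | COc1c(CC=C(C)C)c(O)c(CC=C(C)C)c(O)c1C(=O)c1ccccc1 | target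

Total step count: 6. Longest linear sequence: 5 steps (steps 1, 2, 3, 4 and 6).

Steps most likely to fail

Step 6 (proposed new method). The enolate 14 might add in conjugate fashion to C6 or C4 of 9 and not to the lactone carbonyl. The sequence might also stall after ring opening, if excess enolate deprotonates C2 of 15 and the chain recloses through oxygen on work-up. The fallback uses known chemistry and gives up the ring synthesis; it would set out from 2 and return at 17. 5-Methoxyresorcinol F1 would be acylated with benzonitrile F2 in a Hoesch reaction (ZnCl2, HCl, Et2O, 0 °C) to the ketiminium chloride F3 as a precipitate. Hydrolysis in hot water would then give 2,4-dihydroxy-6-methoxybenzophenone F4 together with its regioisomer, from which it would be separated. Compound F4 would then be C-prenylated twice with 2 (aq. KOH, 0 °C) at its two free ring carbons to give 17.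

Step 2. Proton transfer from the more acidic triketo product to dianion 5, together with slow acylation of the α-branched dianion, might stall the condensation, and the amide base might consume the ester 4. In the fallback the carboxyl carbon would be added last and not the benzoyl group; it would set out from 2 and return at 7. 1-Phenylbutane-1,3-dione F5 would be deprotonated twice (LiN(i-Pr)2, 2 equiv, THF, 0 °C) and alkylated at its methyl carbon with 2 to give 7-methyl-1-phenyloct-6-ene-1,3-dione F6 as the chain-extended diketone. A second double deprotonation and carboxylation with CO2 at the methylene next to the alkyl ketone would give 2-(3-methylbut-2-en-1-yl)-3,5-dioxo-5-phenylpentanoic acid F7 as the open-chain precursor. The acid F7 would be closed to 7 with 1,1'-carbonyldiimidazole in THF.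

Step 4. The ambident anion of 7 might be methylated at the lactone carbonyl oxygen or at C3. The fallback would be a Mitsunobu etherification of 7 with methanol (PPh3, diisopropyl azodicarboxylate, THF, 0 °C → rt). This is a redox condensation in which neutral 7 is the acid partner and no free ambident anion is alkylated, and it is known to place the alkyl group on the 4-oxygen of 4-hydroxy-2-pyranones. It would set out from 7 and return at 9; no new compound would be made on the way, hence the entry F0 in the block below.

Further compounds
F1 | step 6 | 5-methoxyresorcinol (5-methoxybenzene-1,3-diol) | COc1cc(O)cc(O)c1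
F2 | step 6 | benzonitrile | N#Cc1ccccc1
F3 | step 6 | (2,4-dihydroxy-6-methoxyphenyl)(phenyl)methaniminium chloride | COc1cc(O)cc(O)c1C(=[NH2+])c1ccccc1.[Cl-]
F4 | step 6 | 2,4-dihydroxy-6-methoxybenzophenone | COc1cc(O)cc(O)c1C(=O)c1ccccc1
F5 | step 2 | 1-phenylbutane-1,3-dione | CC(=O)CC(=O)c1ccccc1
F6 | step 2 | 7-methyl-1-phenyloct-6-ene-1,3-dione | CC(C)=CCCC(=O)CC(=O)c1ccccc1
F7 | step 2 | 2-(3-methylbut-2-en-1-yl)-3,5-dioxo-5-phenylpentanoic acid (racemic) | OC(=O)C(CC=C(C)C)C(=O)CC(=O)c1ccccc1
F0 | step 4 | none | none
A1 | direct plan | phloroglucinol (benzene-1,3,5-triol) | Oc1cc(O)cc(O)c1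
A2 | direct plan | 2,4,6-trihydroxybenzophenone | O=C(c1ccccc1)c1c(O)cc(O)cc1O
A3 | direct plan | 2,4,6-trihydroxy-3,5-bis(3-methylbut-2-en-1-yl)benzophenone | CC(C)=CCc1c(O)c(CC=C(C)C)c(O)c(C(=O)c2ccccc2)c1O
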